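| flask | substrate | remark | time |
|---|---|---|---|
| Monday's | 10 mM | run made earlier |  |
| Tuesday's | 5 mM | run made earlier |  |
| Saturday's | 20 mM | run made earlier |  |
| west | 10 mM | a single well-mixed tank run continuously and read at steady state, 8.0 min in it on average |  |
| north-east | 10 mM | a closed flask charged with all of it at once and left for 8.0 min | 8.0 min |

| run | time / min | target / % | over-reaction product / % | substrate / % |
|---|---|---|---|---|
| Monday's | 2.00 | 0.9 | 0.3 | 54.7 |
| Monday's | 4.00 | 2.9 | 1.3 | 28.6 |
| Monday's | 6.00 | 3.3 | 1.0 | 16.8 |
| Monday's | 8.00 | 4.0 | 3.8 | 9.1 |
| Tuesday's | 0.833 | 0 | 0 | 78.5 |
| Tuesday's | 2.00 | 0.7 | 0 | 54.1 |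
| Tuesday's | 4.00 | 3.8 | 0 | 29.5 |
| Tuesday's | 10.0 | 5.0 | 6.6 | 4.1 |
| Saturday's | 2.50 | 1.1 | 0 | 46.4 |
| Saturday's | 5.00 | 3.1 | 1.1 | 21.4 |
| Saturday's | 8.00 | 3.8 | 3.0 | 8.5 |
| Saturday's | 10.0 | 4.3 | 5.5 | 4.9 |

(standard deviation of a reading: 0.5 percentage points)

- the set-up with the highest share of target in all that became target or over-reaction product, at the outlet or at the end ("none" if the first two lie within 2 percentage points) (west / north-east / none)
- share of target in all that became target or over-reaction product, at the outlet or at the end, west
- share of target in all that became target or over-reaction product, at the outlet or at the end, north-east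

- the stated concentrations are those of everything mixed, before any reaction; amounts are the same in each set-up
- the earlier runs were made in a closed, stirred flask
- a reading or a percentage of target counts all its forms, free or not
- a reading of substrate is of its free form alone

Amounts come first: at 8.00 min of Monday's run the flask reads target 4.0% and over-reaction product 3.8%, so what does holding target cost per minute? If over-reaction product forms from target in a first-order step, its amount equals a constant times mean target times elapsed time. Monday's target curve, from zero at the start, has a mean reading of 2.28%, so k_L reads 0.209 /min: the loss constant, the fraction of held target passing into product per minute. Tuesday's run at 5 mM reads 0.211 /min, and Saturday's at 20 mM reads 0.219 /min.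

What does this cost in each vessel? Tank west holds target at its outlet level for a mean residence time τ of 8.0 min, so product over target is k_Lτ, 1.67, and the share (the selectivity) is 37.4%. Monday's flask, with the charge and time of north-east, read a mean target of 0.569 of its last reading, so its ratio shrinks by that factor and the share reckoned for north-east reads 51.3%. That is higher than the tank by 14 percentage points, so this reckoning chooses north-east.

The forecast also says north-east, with 53% for north-east, above this reckoning, and 35% for west, below it, the figure for the tank standing “because the tank holds material of all ages”.

The simulation gives 39.3% for west and 53.7% for north-east, so north-east is best.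

    substrate + target ⇌ idle adduct, settled at all times (K = 63.0 /M)
    intermediate B ⇌ intermediate D (K = 2.20, k = 7.90 × 10⁻⁴ /s)
    intermediate A → intermediate C (k = 0.00340 /s)
    intermediate C → intermediate E (k = 0.00190 /s)
    intermediate D ⇌ intermediate E (K = 1.10, k = 0.00220 /s)
    target → over-reaction product (k = 0.00380 /s)
    intermediate C → target (k = 0.0340 /s)
    substrate → intermediate B (k = 0.00430 /s)
    substrate → intermediate A (k = 7.60 × 10⁻⁴ /s)

Flask north-east ends with target 4.21% and over-reaction product 3.62%. Divided by the k_Lτ read from Monday's run, their ratio puts the mean target of flask north-east at an estimated 0.514 of its end value. The same flask read at 2.0 min, reckoned with k_L and a mean of 0.5 of the end value, gives 82.7%, and it stands at 90.7%.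

The readings were computed with constants of no real substance; the scatter is artificial.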